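The flavanone is disconnected at C4–C4a. As long as C8 is unsubstituted, ring A bearing the pyranone at C6 has a local twofold axis through C6 and C8a. The two carbons ortho to O1 (the future C4a and C8) are therefore equivalent. An (S)-3-aryloxy-3-phenylpropanoic acid attached to that unique para oxygen closes ring C by intramolecular Friedel–Crafts acylation to a single constitution, with C2 already fixed by Mitsunobu inversion. The precursor, acid 18, carries only acid-stable benzyl groups: two on ring A and one on the pyranone enol. Hydrogenolysis, masking of the enol, 1,1-dimethylallylation of O7 and Claisen rearrangement then deliver the C8 prenyl group.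

Key step: step 11

Assumption: the C6–C3′ aryl–pyranone axis is not a defined stereoelement of the target; from 20 onwards hindered rotation may appear as interconverting rotamers, all of which lead to 29.

Remarks on the design:
- **Pyranone enol.** An acetal on this vinylogous acid would not be safe in (CF3CO)2O/CF3CO2H. It would also release a methoxymethyl cation next to the free, nucleophilic ring A carbons. The enol is therefore benzylated through the key step, and the acetal is introduced only after ring A has been acylated.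
- **O1 as a chlorine placeholder.** O1 is carried as chlorine until ring A and the pyranone are joined. Electrophilic substitution of 3,5-dialkoxyphenol derivatives does not go reliably to the carbon between the two alkoxy groups, and benzyl ethers do not tolerate directed lithiation. Iodination between two free resorcinol hydroxyls is dependable.
- **Stereochemistry.** C2 is the only stereocentre. (R)-15 gives (S)-16 by inversion, and the descriptor stays S up to 29 because the priority order O > phenyl > CH2 never changes. After ring C is closed no free base is used.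

Step 1
Reactants: 1 3-pentanone
Product: 2 3-(trimethylsilyloxy)pent-2-ene (E/Z mixture; the geometry is irrelevant)
Conditions: Me3SiOTf (1.1 equiv), Et3N (1.3 equiv), CH2Cl2, 0 °C
Reagents that add atoms: trimethylsilyl triflate C[Si](C)(C)OS(=O)(=O)C(F)(F)F
Why: Soft enolisation with O-silylation (silyl enol ether formation) of a symmetric ketone can give only one constitutional enol ether.

Step 2
Reactants: 2 3-(trimethylsilyloxy)pent-2-ene; 3 malonyl dichloride
Product: 4 6-ethyl-4-hydroxy-5-methyl-2H-pyran-2-one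
Conditions: Et2O, −78 °C → rt
Reagents that add atoms: none
Why: Pyranone annulation by double acylation: the enol silane is C-acylated by one acid chloride and the enol oxygen of the resulting 1,3-dicarbonyl closes onto the second one, so the ketone carbon becomes C6 (ethyl) and its α-carbon C5 (methyl).

Step 3
Reactants: 4 6-ethyl-4-hydroxy-5-methyl-2H-pyran-2-one
Product: 5 6-ethyl-4-hydroxy-3-iodo-5-methyl-2H-pyran-2-one
Conditions: NIS (1.05 equiv), MeCN, 0 °C → rt, dark
Reagents that add atoms: N-iodosuccinimide O=C1CCC(=O)N1I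
Why: Electrophilic iodination of an enolised 1,3-dicarbonyl unit can only take place at C3, the single unsubstituted and most nucleophilic ring carbon.

Step 4
Reactants: 5 6-ethyl-4-hydroxy-3-iodo-5-methyl-2H-pyran-2-one
Product: 6 4-(benzyloxy)-6-ethyl-3-iodo-5-methyl-2H-pyran-2-one
Conditions: BnBr (1.2 equiv), K2CO3 (1.5 equiv), DMF, rt → 40 °C
Reagents that add atoms: benzyl bromide BrCc1ccccc1
Why: Williamson-type O-alkylation of the vinylogous carboxylate is favoured because iodine blocks C3 against C-benzylation, and a minor 2-O-benzyl 4-pyranone isomer would be removed by chromatography.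

Step 5
Reactants: 7 5-chlorobenzene-1,3-diol (5-chlororesorcinol)
Product: 8 5-chloro-2-iodobenzene-1,3-diol
Conditions: I2 (1.05 equiv), NaHCO3 (1.1 equiv), H2O, 0 °C → rt
Reagents that add atoms: iodine II
Why: Electrophilic aromatic iodination of resorcinols in aqueous bicarbonate goes to the carbon between the two hydroxyls, and the chlorine at C5 additionally shields the alternative carbons C4 and C6.

Step 6
Reactants: 8 5-chloro-2-iodobenzene-1,3-diol
Product: 9 1,3-bis(benzyloxy)-5-chloro-2-iodobenzene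
Conditions: BnBr (2.3 equiv), K2CO3 (3 equiv), DMF, rt
Reagents that add atoms: benzyl bromide BrCc1ccccc1
Why: Williamson ether synthesis on two equivalent and fairly acidic phenols is routine and leaves both carbon–halogen bonds untouched.

Step 7
Reactants: 9 1,3-bis(benzyloxy)-5-chloro-2-iodobenzene; 6 4-(benzyloxy)-6-ethyl-3-iodo-5-methyl-2H-pyran-2-one
Product: 12 4-(benzyloxy)-3-[2,6-bis(benzyloxy)-4-chlorophenyl]-6-ethyl-5-methyl-2H-pyran-2-one, via aryllithium 10 (not isolated), via arylzinc chloride 11 (not isolated)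
Conditions: 9, n-BuLi (1.05 equiv), THF, −78 °C; ZnCl2 (1.1 equiv), −78 °C → rt; 6 (1.15 equiv), Pd2(dba)3 (2.5 mol %), RuPhos (10 mol %), 60 °C
Reagents that add atoms: n-butyllithium [Li]CCCC (lithium of 10); zinc dichloride Cl[Zn]Cl (zinc and chlorine of 11)
Why: Negishi coupling: iodine–lithium exchange at −78 °C outruns any attack on the benzyl ethers or the C–Cl bond, the derived arylzinc is non-basic, a bulky electron-rich biarylphosphine on zerovalent palladium is the established answer to bonds flanked by four ortho substituents, and oxidative addition selects the C–I bond of 6 and leaves the aryl chloride for step 8.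

Step 8
Reactants: 12 4-(benzyloxy)-3-[2,6-bis(benzyloxy)-4-chlorophenyl]-6-ethyl-5-methyl-2H-pyran-2-one
Product: 14 4-(benzyloxy)-3-[2,6-bis(benzyloxy)-4-hydroxyphenyl]-6-ethyl-5-methyl-2H-pyran-2-one, via pinacol boronate 13 (not isolated)
Conditions: B2pin2 (1.3 equiv), Pd2(dba)3 (2 mol %), XPhos (8 mol %), KOAc (3 equiv), dioxane, 90 °C; then NaBO3·4H2O (4 equiv), THF/H2O, rt
Reagents that add atoms: bis(pinacolato)diboron CC1(C)OB(OC1(C)C)B1OC(C)(C)C(C)(C)O1 (boryl group of 13); sodium perborate [Na+].[O-]OB=O (phenol oxygen of 14)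
Why: Miyaura borylation of the unhindered aryl chloride followed by oxidative ipso-hydroxylation of the boronate in the same flask turns the chlorine placeholder into the unique phenol (future O1) under weakly basic conditions that the benzylated pyranone should tolerate.

Step 9
Reactants: 14 4-(benzyloxy)-3-[2,6-bis(benzyloxy)-4-hydroxyphenyl]-6-ethyl-5-methyl-2H-pyran-2-one; 15 ethyl (R)-3-hydroxy-3-phenylpropanoate
Product: 16 ethyl (S)-3-{3,5-bis(benzyloxy)-4-[4-(benzyloxy)-6-ethyl-5-methyl-2-oxo-2H-pyran-3-yl]phenoxy}-3-phenylpropanoate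
Conditions: 15 (1.5 equiv), PPh3 (1.6 equiv), DIAD (1.6 equiv, slow addition), toluene, 0 °C → rt
Reagents that add atoms: none
Why: Mitsunobu etherification: the unhindered phenol displaces the oxyphosphonium derivative of the secondary benzylic alcohol by SN2 with inversion, so (R)-15 sets the (S) configuration of the future C2, while an apolar solvent at low temperature suppresses ionisation and an excess of cheap 15 makes up for loss by elimination.

Step 10
Reactants: 16 ethyl (S)-3-{3,5-bis(benzyloxy)-4-[4-(benzyloxy)-6-ethyl-5-methyl-2-oxo-2H-pyran-3-yl]phenoxy}-3-phenylpropanoate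
Product: 18 (S)-3-{3,5-bis(benzyloxy)-4-[4-(benzyloxy)-6-ethyl-5-methyl-2-oxo-2H-pyran-3-yl]phenoxy}-3-phenylpropanoic acid, via lithium carboxylate 17 (not isolated)
Conditions: LiOH·H2O (2.5 equiv), THF/H2O, 0 °C → rt; 1 M HCl to pH 3, 0 °C
Reagents that add atoms: lithium hydroxide [Li+].[OH-]
Why: Saponification: hydroxide attack at the unhindered ethyl ester is far faster than α-deprotonation and the carboxylate formed no longer enolises, so E1cB loss of the phenoxide is avoided, while the fully substituted and shielded pyranone should not open at this temperature.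

Step 11
Reactants: 18 (S)-3-{3,5-bis(benzyloxy)-4-[4-(benzyloxy)-6-ethyl-5-methyl-2-oxo-2H-pyran-3-yl]phenoxy}-3-phenylpropanoic acid
Product: 20 (S)-5,7-bis(benzyloxy)-6-[4-(benzyloxy)-6-ethyl-5-methyl-2-oxo-2H-pyran-3-yl]flavanone, via acyl trifluoroacetate 19 (not isolated)
Conditions: (CF3CO)2O (1.5 equiv), CH2Cl2 (0.03 M), 0 °C; cold aq NaHCO3 quench
Reagents that add atoms: trifluoroacetic anhydride O=C(OC(=O)C(F)(F)F)C(F)(F)F (trifluoroacetyl group of 19)
Why: Trifluoroacetic anhydride turns acid 18 into acyl trifluoroacetate 19, whose acyl carbon (C4) is attacked by the ring A carbon ortho to O1 to give an arenium ion that loses a proton, which is the intramolecular Friedel–Crafts acylation long used to convert 3-aryloxypropanoic acids into chroman-4-ones. Ring C closes in a 6-exo-trig mode at the acyl carbon, its six atoms being O1, C2, C3, C4, C4a and C8a. No stereocentre is created: C2 is a spectator set in step 9, and its C–O bond should hold because the β-acyl group destabilises a benzylic cation and the medium is only dilute CF3CO2H at 0 °C, which is also too mild for retro-oxa-Michael opening of 20. Regioselectivity is secured by the substrate, since the two carbons ortho to O1 are exchanged by the local twofold axis through C8a and C6 and either closure gives the same constitution. The attacked carbon is activated by all three ring oxygens (ortho, ortho and para), so cyclisation should outrun intermolecular trifluoroacetylation, and the new C4 carbonyl then deactivates ring A. The three benzyl groups are inert to CF3CO2H at this temperature, so no carbocation is released next to the nucleophilic ring.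

Step 12
Reactants: 20 (S)-5,7-bis(benzyloxy)-6-[4-(benzyloxy)-6-ethyl-5-methyl-2-oxo-2H-pyran-3-yl]flavanone
Product: 21 (S)-6-(6-ethyl-4-hydroxy-5-methyl-2-oxo-2H-pyran-3-yl)-5,7-dihydroxyflavanone
Conditions: H2 (1 atm), 10% Pd/C, EtOAc/THF, rt
Reagents that add atoms: none
Why: Catalytic hydrogenolysis of benzyl ethers under neutral conditions frees O5, O7 and the pyranone enol in one operation, while the tetrasubstituted pyranone double bonds, the aryl ketone and the cyclic C2–O1 bond react much more slowly, as is usual for benzylated flavanones.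

Step 13
Reactants: 21 (S)-6-(6-ethyl-4-hydroxy-5-methyl-2-oxo-2H-pyran-3-yl)-5,7-dihydroxyflavanone
Product: 22 (S)-6-[6-ethyl-4-(methoxymethoxy)-5-methyl-2-oxo-2H-pyran-3-yl]-5,7-dihydroxyflavanone
Conditions: MOMCl (1.0 equiv), iPr2NEt (1.05 equiv), CH2Cl2/THF, −20 → 0 °C
Reagents that add atoms: chloromethyl methyl ether COCCl
Why: Chemoselective O-alkylation (MOM acetal formation): the pyranone enol is a vinylogous carboxylic acid and clearly the most acidic hydroxyl, so one equivalent of amine ionises it alone, 5-OH is tied up in the hydrogen bond to C4=O, no free amine is left to threaten C2, and alkylation at either oxygen of the ambident anion would be acceptable because step 17 erases the difference.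

Step 14
Reactants: 23 2-methylbut-3-en-2-ol
Product: 25 tert-butyl (2-methylbut-3-en-2-yl) carbonate, via lithium alkoxide 24 (not isolated)
Conditions: n-BuLi (1.05 equiv), THF, −78 → 0 °C; Boc2O (1.05 equiv), 0 °C → rt; H2O
Reagents that add atoms: n-butyllithium [Li]CCCC (lithium of 24); di-tert-butyl dicarbonate CC(C)(C)OC(=O)OC(=O)OC(C)(C)C
Why: O-acylation of a preformed tertiary alkoxide with a dicarbonate is the standard way to mixed tertiary allylic carbonates.

Step 15
Reactants: 22 (S)-6-[6-ethyl-4-(methoxymethoxy)-5-methyl-2-oxo-2H-pyran-3-yl]-5,7-dihydroxyflavanone; 25 tert-butyl (2-methylbut-3-en-2-yl) carbonate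
Product: 26 (S)-6-[6-ethyl-4-(methoxymethoxy)-5-methyl-2-oxo-2H-pyran-3-yl]-5-hydroxy-7-[(2-methylbut-3-en-2-yl)oxy]flavanone
Conditions: 25 (1.5 equiv), Pd(PPh3)4 (5 mol %), THF, 0 °C, short reaction time
Reagents that add atoms: none
Why: Tsuji–Trost O-allylation: zerovalent palladium ionises 25 to a 1,1-dimethyl-π-allyl complex and tert-butoxide, which deprotonates only the free 7-OH (5-OH is chelated and the enol is masked), and at 0 °C the phenoxide attacks the more substituted allyl terminus under kinetic control, with no added base that could racemise C2 by retro-oxa-Michael opening.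

Step 16
Reactants: 26 (S)-6-[6-ethyl-4-(methoxymethoxy)-5-methyl-2-oxo-2H-pyran-3-yl]-5-hydroxy-7-[(2-methylbut-3-en-2-yl)oxy]flavanone
Product: 28 (S)-6-[6-ethyl-4-(methoxymethoxy)-5-methyl-2-oxo-2H-pyran-3-yl]-5,7-dihydroxy-8-(3-methylbut-2-en-1-yl)flavanone, via cyclohexadienone 27 (not isolated)
Conditions: toluene (degassed), 110 °C
Reagents that add atoms: none
Why: Aromatic Claisen rearrangement: the gem-dimethyl-substituted allyl aryl ether shifts [3,3] at moderate temperature to the only free ortho carbon C8 (C6 is blocked), which inverts the allyl unit into a prenyl group, and dienone 27 rearomatises by tautomerisation under neutral conditions that leave C2 untouched.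

Step 17
Reactants: 28 (S)-6-[6-ethyl-4-(methoxymethoxy)-5-methyl-2-oxo-2H-pyran-3-yl]-5,7-dihydroxy-8-(3-methylbut-2-en-1-yl)flavanone
Product: 29 (S)-6-(6-ethyl-4-hydroxy-5-methyl-2-oxo-2H-pyran-3-yl)-5,7-dihydroxy-8-(3-methylbut-2-en-1-yl)flavanone (target)
Conditions: cat. HCl (0.1 M), MeOH/CH2Cl2, 0 °C → rt
Reagents that add atoms: none
Why: Acid-catalysed acetal exchange (MOM cleavage): as the acetal of a vinylogous carboxylic acid the group is far more labile than an aryl MOM ether, so catalytic HCl in methanol suffices, and under these conditions neither chroman formation from the o-prenylphenol nor opening of ring C is expected.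

Compound list
1 | 3-pentanone | CCC(=O)CC | starting material
2 | 3-(trimethylsilyloxy)pent-2-ene (E/Z mixture) | CC=C(CC)O[Si](C)(C)C | intermediate
3 | malonyl dichloride | O=C(Cl)CC(=O)Cl | starting material
4 | 6-ethyl-4-hydroxy-5-methyl-2H-pyran-2-one | CCc1oc(=O)cc(O)c1C | intermediate
5 | 6-ethyl-4-hydroxy-3-iodo-5-methyl-2H-pyran-2-one | CCc1oc(=O)c(I)c(O)c1C | intermediate
6 | 4-(benzyloxy)-6-ethyl-3-iodo-5-methyl-2H-pyran-2-one | CCc1oc(=O)c(I)c(OCc2ccccc2)c1C | intermediate
7 | 5-chlorobenzene-1,3-diol | Oc1cc(O)cc(Cl)c1 | starting material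
8 | 5-chloro-2-iodobenzene-1,3-diol | Oc1cc(Cl)cc(O)c1I | intermediate
9 | 1,3-bis(benzyloxy)-5-chloro-2-iodobenzene | Clc1cc(OCc2ccccc2)c(I)c(OCc2ccccc2)c1 | intermediate
10 | [2,6-bis(benzyloxy)-4-chlorophenyl]lithium (not isolated) | [Li]c1c(OCc2ccccc2)cc(Cl)cc1OCc1ccccc1 | intermediate
11 | [2,6-bis(benzyloxy)-4-chlorophenyl]zinc chloride (not isolated) | Cl[Zn]c1c(OCc2ccccc2)cc(Cl)cc1OCc1ccccc1 | intermediate
12 | 4-(benzyloxy)-3-[2,6-bis(benzyloxy)-4-chlorophenyl]-6-ethyl-5-methyl-2H-pyran-2-one | CCc1oc(=O)c(-c2c(OCc3ccccc3)cc(Cl)cc2OCc2ccccc2)c(OCc2ccccc2)c1C | intermediate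
13 | 4-(benzyloxy)-3-[2,6-bis(benzyloxy)-4-(4,4,5,5-tetramethyl-1,3,2-dioxaborolan-2-yl)phenyl]-6-ethyl-5-methyl-2H-pyran-2-one (not isolated) | CCc1oc(=O)c(-c2c(OCc3ccccc3)cc(B3OC(C)(C)C(C)(C)O3)cc2OCc2ccccc2)c(OCc2ccccc2)c1C | intermediate
14 | 4-(benzyloxy)-3-[2,6-bis(benzyloxy)-4-hydroxyphenyl]-6-ethyl-5-methyl-2H-pyran-2-one | CCc1oc(=O)c(-c2c(OCc3ccccc3)cc(O)cc2OCc2ccccc2)c(OCc2ccccc2)c1C | intermediate
15 | ethyl (R)-3-hydroxy-3-phenylpropanoate | CCOC(=O)C[C@@H](O)c1ccccc1 | starting material
16 | ethyl (S)-3-{3,5-bis(benzyloxy)-4-[4-(benzyloxy)-6-ethyl-5-methyl-2-oxo-2H-pyran-3-yl]phenoxy}-3-phenylpropanoate | CCc1oc(=O)c(-c2c(OCc3ccccc3)cc(O[C@@H](CC(=O)OCC)c3ccccc3)cc2OCc2ccccc2)c(OCc2ccccc2)c1C | intermediate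
17 | lithium (S)-3-{3,5-bis(benzyloxy)-4-[4-(benzyloxy)-6-ethyl-5-methyl-2-oxo-2H-pyran-3-yl]phenoxy}-3-phenylpropanoate (not isolated) | CCc1oc(=O)c(-c2c(OCc3ccccc3)cc(O[C@@H](CC(=O)[O-])c3ccccc3)cc2OCc2ccccc2)c(OCc2ccccc2)c1C.[Li+] | intermediate
18 | (S)-3-{3,5-bis(benzyloxy)-4-[4-(benzyloxy)-6-ethyl-5-methyl-2-oxo-2H-pyran-3-yl]phenoxy}-3-phenylpropanoic acid | CCc1oc(=O)c(-c2c(OCc3ccccc3)cc(O[C@@H](CC(=O)O)c3ccccc3)cc2OCc2ccccc2)c(OCc2ccccc2)c1C | intermediate
19 | mixed anhydride of 18 and trifluoroacetic acid (not isolated) | CCc1oc(=O)c(-c2c(OCc3ccccc3)cc(O[C@@H](CC(=O)OC(=O)C(F)(F)F)c3ccccc3)cc2OCc2ccccc2)c(OCc2ccccc2)c1C | intermediate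
20 | (S)-5,7-bis(benzyloxy)-6-[4-(benzyloxy)-6-ethyl-5-methyl-2-oxo-2H-pyran-3-yl]flavanone | CCc1oc(=O)c(-c2c(OCc3ccccc3)cc3c(c2OCc2ccccc2)C(=O)C[C@@H](c2ccccc2)O3)c(OCc2ccccc2)c1C | intermediate
21 | (S)-6-(6-ethyl-4-hydroxy-5-methyl-2-oxo-2H-pyran-3-yl)-5,7-dihydroxyflavanone | CCc1oc(=O)c(-c2c(O)cc3c(c2O)C(=O)C[C@@H](c2ccccc2)O3)c(O)c1C | intermediate
22 | (S)-6-[6-ethyl-4-(methoxymethoxy)-5-methyl-2-oxo-2H-pyran-3-yl]-5,7-dihydroxyflavanone | CCc1oc(=O)c(-c2c(O)cc3c(c2O)C(=O)C[C@@H](c2ccccc2)O3)c(OCOC)c1C | intermediate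
23 | 2-methylbut-3-en-2-ol | CC(C)(O)C=C | starting material
24 | lithium 2-methylbut-3-en-2-olate (not isolated) | CC(C)([O-])C=C.[Li+] | intermediate
25 | tert-butyl (2-methylbut-3-en-2-yl) carbonate | CC(C)(C=C)OC(=O)OC(C)(C)C | intermediate
26 | (S)-6-[6-ethyl-4-(methoxymethoxy)-5-methyl-2-oxo-2H-pyran-3-yl]-5-hydroxy-7-[(2-methylbut-3-en-2-yl)oxy]flavanone | CCc1oc(=O)c(-c2c(OC(C)(C)C=C)cc3c(c2O)C(=O)C[C@@H](c2ccccc2)O3)c(OCOC)c1C | intermediate
27 | C8-prenylated cyclohexa-2,4-dienone tautomer of 28 (C8 transient and undefined; not isolated) | CCc1oc(=O)c(C2=C(O)C3=C(O[C@H](c4ccccc4)CC3=O)C(CC=C(C)C)C2=O)c(OCOC)c1C | intermediate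
28 | (S)-6-[6-ethyl-4-(methoxymethoxy)-5-methyl-2-oxo-2H-pyran-3-yl]-5,7-dihydroxy-8-(3-methylbut-2-en-1-yl)flavanone | CCc1oc(=O)c(-c2c(O)c(CC=C(C)C)c3c(c2O)C(=O)C[C@@H](c2ccccc2)O3)c(OCOC)c1C | intermediate
29 | (S)-6-(6-ethyl-4-hydroxy-5-methyl-2-oxo-2H-pyran-3-yl)-5,7-dihydroxy-8-(3-methylbut-2-en-1-yl)flavanone | CCc1oc(=O)c(-c2c(O)c(CC=C(C)C)c3c(c2O)C(=O)C[C@@H](c2ccccc2)O3)c(O)c1C | target

Total step count: 17.
Longest linear sequence: 14 (steps 1–4, 7–13, 15–17). Steps 5–6 and step 14 are side branches.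

Steps most likely to fail

**Step 11 (key step).**
- What may go wrong: the activated acid may fragment or ionise at the benzylic C2–O1 bond, with loss of the phenol or erosion of configuration. Ring A may also be trifluoroacetylated faster than it cyclises.
- Fallback: the same C4–C4a bond is made with reversed polarity, by halogen–metal exchange and anionic closure (Parham-type cyclisation), which is known chemistry for enantiopure 2-substituted chroman-4-ones.
- Route: it sets out from 18. Coupling with MeNH(OMe)·HCl (EDC·HCl, N-methylmorpholine, CH2Cl2, 0 °C) gives (S)-3-{3,5-bis(benzyloxy)-4-[4-(benzyloxy)-6-ethyl-5-methyl-2-oxo-2H-pyran-3-yl]phenoxy}-N-methoxy-N-methyl-3-phenylpropanamide F1. NIS (1 equiv, MeCN, 0 °C) iodinates one of the two equivalent carbons ortho to O1 and gives the 2-iodophenoxy amide F2. Iodine–magnesium exchange with iPrMgCl·LiCl (THF, −40 °C) gives the arylmagnesium chloride F3. This adds to the amide carbonyl in the same flask and comes back to the route at 20 after aqueous NH4Cl.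
- Symmetry still guarantees one regioisomer in the iodination, and no acid touches C2.

**Step 7.**
- What may go wrong: transmetalation and reductive elimination between two doubly ortho-substituted carbons may be so slow that protodemetalation of the arylzinc and reduction of the C–I bond take over.
- Fallback: ligand coupling on tetravalent lead, a known way to join 2,6-disubstituted aryl groups to the central carbon of cyclic 1,3-dicarbonyl compounds.
- Route: it sets out from 9 and 4, so steps 3 and 4 are then not needed. Aryllithium 10, made as in step 7, is quenched with Bu3SnCl to give tributyl[2,6-bis(benzyloxy)-4-chlorophenyl]stannane F4. Tin–lead exchange with Pb(OAc)4 (cat. Hg(OAc)2, CHCl3, 40 °C) gives [2,6-bis(benzyloxy)-4-chlorophenyl]lead triacetate F5. This arylates C3 of pyranone 4 (pyridine, CHCl3, 40–60 °C) to give 3-[2,6-bis(benzyloxy)-4-chlorophenyl]-6-ethyl-4-hydroxy-5-methyl-2H-pyran-2-one F6. O-benzylation (BnBr, K2CO3, DMF) comes back to the route at 12.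

**Step 9.**
- What may go wrong: the activated alcohol may undergo β-elimination, since its α-hydrogens are acidified by the ester. It may also ionise partly at the benzylic carbon. The results would be consumption of the alcohol and erosion of enantiopurity.
- Fallback: etherify with an alcohol that has no acidifying group and unmask the acid oxidatively.
- Route: it sets out from 14. Mitsunobu reaction (PPh3, DIAD, toluene, 0 °C) with commercial (R)-1-phenylbut-3-en-1-ol (C=CC[C@@H](O)c1ccccc1) gives, with inversion, 4-(benzyloxy)-3-{2,6-bis(benzyloxy)-4-[(S)-1-phenylbut-3-en-1-yloxy]phenyl}-6-ethyl-5-methyl-2H-pyran-2-one F7. Lemieux–Johnson cleavage (cat. OsO4, NaIO4, 2,6-lutidine, dioxane/H2O) gives (S)-3-{3,5-bis(benzyloxy)-4-[4-(benzyloxy)-6-ethyl-5-methyl-2-oxo-2H-pyran-3-yl]phenoxy}-3-phenylpropanal F8. Pinnick oxidation (NaClO2, NaH2PO4, 2-methylbut-2-ene, t-BuOH/H2O) comes back to the route at 18, bypassing 16 and step 10.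

Further compounds
F1 | step 11 | (S)-3-{3,5-bis(benzyloxy)-4-[4-(benzyloxy)-6-ethyl-5-methyl-2-oxo-2H-pyran-3-yl]phenoxy}-N-methoxy-N-methyl-3-phenylpropanamide | CCc1oc(=O)c(-c2c(OCc3ccccc3)cc(O[C@@H](CC(=O)N(C)OC)c3ccccc3)cc2OCc2ccccc2)c(OCc2ccccc2)c1C
F2 | step 11 | (S)-3-{3,5-bis(benzyloxy)-4-[4-(benzyloxy)-6-ethyl-5-methyl-2-oxo-2H-pyran-3-yl]-2-iodophenoxy}-N-methoxy-N-methyl-3-phenylpropanamide | CCc1oc(=O)c(-c2c(OCc3ccccc3)cc(O[C@@H](CC(=O)N(C)OC)c3ccccc3)c(I)c2OCc2ccccc2)c(OCc2ccccc2)c1C
F3 | step 11 | arylmagnesium chloride derived from F2 (MgCl in place of I) | CCc1oc(=O)c(-c2c(OCc3ccccc3)cc(O[C@@H](CC(=O)N(C)OC)c3ccccc3)c([Mg]Cl)c2OCc2ccccc2)c(OCc2ccccc2)c1C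
F4 | step 7 | tributyl[2,6-bis(benzyloxy)-4-chlorophenyl]stannane | CCCC[Sn](CCCC)(CCCC)c1c(OCc2ccccc2)cc(Cl)cc1OCc1ccccc1
F5 | step 7 | [2,6-bis(benzyloxy)-4-chlorophenyl]lead triacetate | CC(=O)O[Pb](OC(C)=O)(OC(C)=O)c1c(OCc2ccccc2)cc(Cl)cc1OCc1ccccc1
F6 | step 7 | 3-[2,6-bis(benzyloxy)-4-chlorophenyl]-6-ethyl-4-hydroxy-5-methyl-2H-pyran-2-one | CCc1oc(=O)c(-c2c(OCc3ccccc3)cc(Cl)cc2OCc2ccccc2)c(O)c1C
F7 | step 9 | 4-(benzyloxy)-3-{2,6-bis(benzyloxy)-4-[(S)-1-phenylbut-3-en-1-yloxy]phenyl}-6-ethyl-5-methyl-2H-pyran-2-one | CCc1oc(=O)c(-c2c(OCc3ccccc3)cc(O[C@@H](CC=C)c3ccccc3)cc2OCc2ccccc2)c(OCc2ccccc2)c1C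
F8 | step 9 | (S)-3-{3,5-bis(benzyloxy)-4-[4-(benzyloxy)-6-ethyl-5-methyl-2-oxo-2H-pyran-3-yl]phenoxy}-3-phenylpropanal | CCc1oc(=O)c(-c2c(OCc3ccccc3)cc(O[C@@H](CC=O)c3ccccc3)cc2OCc2ccccc2)c(OCc2ccccc2)c1C
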